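**Plan**

- Numbering of the target (spiro[5.5]undecane): C6 spiro, C7 CH(Et), C8 CH(Me), C9 CH(Ar), C10 CH(Me), C11 CH(Ar); Ar = 2,4,5-trimethoxyphenyl.
- Retrosynthesis cuts C7–C8 and C9–C10, and with them the spiro bond C6–C11. The target falls into one 4-hydroxy-2,5-dimethoxyphenyl C3 unit and two (Z)-asarone units.
- Enabling feature: C7, C9 and C11 are alternating benzylic carbons, and C7 is benzylic to the ring that becomes the dienone, whose C6 lies para to its oxygen. One cation can therefore pass from C7 to C9 to C11 by two head-to-tail alkene additions and be quenched by ipso attack of that ring.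
- Forward: two routine steps give the p-hydroxybenzylic alcohol. One acid-catalysed cascade then joins the chain (C7–C8, C9–C10), closes the cyclohexane (C6–C11) and creates the dienone. The para-OH is the only activating group and ends as the C3 carbonyl, so nothing has to be removed.
- Stereochemistry: C7 from a chiral counter-anion; C8, C9 and C10 by acyclic relay (open transition states on the (Z)-alkene, A(1,3) strain); C11 and C6 from the chair-like ring closure.

Key step: step 3

Remark: the SMILES fixes six stereocentres; if rotation about the hindered aryl–ring bonds at C9 and C11 is slow, the rotamer population is left to thermal equilibration.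

**Route**

Step 1
Reactants: 1 4-bromo-2,5-dimethoxybenzaldehyde
Product: 2 rac-1-(4-bromo-2,5-dimethoxyphenyl)propan-1-ol
Conditions: EtMgBr (1.3 equiv), THF, -78 to 0 °C; aq. NH4Cl
Reagents that add atoms: ethylmagnesium bromide, CC[Mg]Br
Why: Grignard 1,2-addition to a non-enolisable aryl aldehyde; the carbinol centre is left racemic on purpose because it is erased at the quinone methide stage of step 3.

Step 2
Reactants: 2 rac-1-(4-bromo-2,5-dimethoxyphenyl)propan-1-ol
Product: 5 rac-4-(1-hydroxypropyl)-2,5-dimethoxyphenol, via aryllithium alkoxide 3 (not isolated), via lithium aryltrimethoxyborate 4 (not isolated)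
Conditions: n-BuLi (2.2 equiv), THF, -78 °C; B(OMe)3, -78 °C to rt; 30% aq. H2O2, 0 °C; aq. NH4Cl to pH 7
Reagents that add atoms: hydrogen peroxide, OO
Why: Alkoxide formation, Br/Li exchange, borylation and peroxide oxidation of the aryl–boron bond (C-to-O migration) should install the para-OH that later triggers and terminates the cascade; no stereocentre is set.

Step 3
Reactants: 5 rac-4-(1-hydroxypropyl)-2,5-dimethoxyphenol, 6 (Z)-asarone (two molecules are incorporated)
Product: 10 tatanan B, via p-quinone methide 7 (not isolated), via dimeric benzylic cation 8 (not isolated), via trimeric benzylic cation 9 (not isolated)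
Conditions: chiral BINOL-derived imidodiphosphorimidate acid (IDPi, 5 mol%, antipode selected for (R)-C7), 6 (3 equiv), 5 Å MS, CH2Cl2, -60 to -20 °C, 5 added over 6 h; Et3N quench
Reagents that add atoms: none
Why: Proposed new method: the acid dehydrates 5 to p-quinone methide 7, its O-protonated form is attacked at the exocyclic carbon by the β-carbon of 6 to give benzylic cation 8, a second 6 adds in the same way to give cation 9, and the ring carbon para to the phenol OH then attacks the C11 cation with loss of the O–H proton, which returns the catalyst. Closest known reaction types are chiral-acid-catalysed 1,6-additions to in situ p-quinone methides, acid-catalysed head-to-tail oligomerisation of propenylbenzenes and ipso-Friedel–Crafts spirocyclisation of para-substituted phenols; what is new is their union in one catalytic enantioselective three-component cascade. The cyclohexane is the only ring closed, by ipso (spiro, exo with respect to the arene C=C) attack through a chair that places the ethyl group, both aryl groups and the C10 methyl equatorial. C7 is set by the chiral anion, which leaves one face of the ion-paired cation open; C8 and C10 by open antiperiplanar transition states in which the alkyl arm of the cation sits in the empty quadrant beside the vinylic H of the (Z)-alkene; C9 by A(1,3)-strain-controlled attack anti to the larger C8 substituent; C11 and C6 by the chair, the OMe-bearing dienone carbon going equatorial so that only the flat CH= is syn-axial to the C8 methyl. The step needs cross-coupling over homo-oligomerisation, chain stop after two alkenes and alkene capture of 8 in preference to indane formation: the free para-OH makes 5 the component that ionises most readily (5 is added slowly to excess 6) and makes C6 the best internal nucleophile once the chain can reach it through a six-membered transition state, while the propenyl π-bond is far more nucleophilic than any arene C–H position available to 8.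

**Compound list**

1 | 4-bromo-2,5-dimethoxybenzaldehyde | O=Cc1cc(OC)c(Br)cc1OC | starting material
2 | rac-1-(4-bromo-2,5-dimethoxyphenyl)propan-1-ol | CCC(O)c1cc(OC)c(Br)cc1OC | intermediate
3 | lithium 1-(4-lithio-2,5-dimethoxyphenyl)propan-1-olate (racemic) | CCC(O[Li])c1cc(OC)c([Li])cc1OC | intermediate (not isolated)
4 | lithium trimethoxy[4-(1-lithiooxypropyl)-2,5-dimethoxyphenyl]borate (racemic) | CCC(O[Li])c1cc(OC)c(cc1OC)[B-](OC)(OC)OC.[Li+] | intermediate (not isolated)
5 | rac-4-(1-hydroxypropyl)-2,5-dimethoxyphenol | CCC(O)c1cc(OC)c(O)cc1OC | intermediate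
6 | (Z)-asarone (β-asarone, 1,2,4-trimethoxy-5-[(Z)-prop-1-enyl]benzene) | C/C=C\c1cc(OC)c(OC)cc1OC | starting material
7 | (E)-2,5-dimethoxy-4-propylidenecyclohexa-2,5-dien-1-one | CC/C=C1\C=C(OC)C(=O)C=C1OC | intermediate (not isolated)
8 | dimeric benzylic cation, ArCH(+)–CH(Me)–CH(Et)–(4-hydroxy-2,5-dimethoxyphenyl), C7 and C8 configured as in 10, ion pair with the catalyst anion | CC[C@@H](c1cc(OC)c(O)cc1OC)[C@H](C)[CH+]c1cc(OC)c(OC)cc1OC | intermediate (not isolated)
9 | trimeric benzylic cation, ArCH(+)–CH(Me)–CH(Ar)–CH(Me)–CH(Et)–(4-hydroxy-2,5-dimethoxyphenyl), C7 to C10 configured as in 10, ion pair with the catalyst anion | CC[C@@H](c1cc(OC)c(O)cc1OC)[C@H](C)[C@H](c1cc(OC)c(OC)cc1OC)[C@@H](C)[CH+]c1cc(OC)c(OC)cc1OC | intermediate (not isolated)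
10 | tatanan B, (6S,7R,8S,9S,10R,11R)-7-ethyl-1,4-dimethoxy-8,10-dimethyl-9,11-bis(2,4,5-trimethoxyphenyl)spiro[5.5]undeca-1,4-dien-3-one | CC[C@@H]1[C@H](C)[C@H](c2cc(OC)c(OC)cc2OC)[C@@H](C)[C@H](c2cc(OC)c(OC)cc2OC)[C@]12C=C(OC)C(=O)C=C2OC | target

Total step count: 3. Longest linear sequence: 3 steps (1 to 2 to 5 to 10).

**Steps most likely to fail**

Step 3. The three-component cation cascade may lose its order of events: the alkene may oligomerise with itself, cation 8 may be captured early by an arene position, and the catalyst may discriminate the faces of the first cation poorly. The fallback sets out from 5, returns to the route at 10, and makes the same three bonds one at a time with known reaction types.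
- An organocatalytic SN1-type α-alkylation of propanal with the cation from 5 (chiral 5-benzyl-2,2,3-trimethylimidazolidin-4-one TFA salt, appropriate antipode, Et2O, 0 °C) should give (2S,3R)-3-(4-hydroxy-2,5-dimethoxyphenyl)-2-methylpentanal F1. The catalyst sets C8, and the C7 epimer is removed by chromatography.
- Addition of 2,4,5-trimethoxyphenylmagnesium bromide (3 equiv, THF, 0 °C) should give (2S,3R)-3-(4-hydroxy-2,5-dimethoxyphenyl)-2-methyl-1-(2,4,5-trimethoxyphenyl)pentan-1-ol F2 as a carbinol mixture, both epimers being usable.
- The commercial ketone 1-(2,4,5-trimethoxyphenyl)propan-1-one is converted (LiN(iPr)2, TMSCl, THF, -78 °C) into (Z)-trimethyl{[1-(2,4,5-trimethoxyphenyl)prop-1-enyl]oxy}silane F3.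
- Acid-catalysed SN1 alkylation of F3 by F2 (HBF4·OEt2, 10 mol%, CH2Cl2, -78 °C) should give (2R,3S,4S,5R)-5-(4-hydroxy-2,5-dimethoxyphenyl)-2,4-dimethyl-1,3-bis(2,4,5-trimethoxyphenyl)heptan-1-one F4. Attack on the α-branched benzylic cation is A(1,3)-controlled, and the centre α to the ketone can be corrected by base equilibration if needed.
- NaBH4 (MeOH, 0 °C) should give (2R,3S,4S,5R)-5-(4-hydroxy-2,5-dimethoxyphenyl)-2,4-dimethyl-1,3-bis(2,4,5-trimethoxyphenyl)heptan-1-ol F5 as a carbinol mixture.
- Ionisation of F5 (TFA, CH2Cl2, -20 °C) and ipso-Friedel–Crafts closure by the phenol through the same chair should give 10.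

Step 2. The aryllithium may be protonated or butylated before borylation, and the electron-rich p-hydroxybenzylic alcohol may expel hydroxide to a quinone methide during the basic oxidative work-up. The fallback sets out from 2 and returns at 5 without organolithium chemistry. Miyaura borylation (B2pin2, Pd(dppf)Cl2 3 mol%, KOAc, 1,4-dioxane, 80 °C) should give the isolable rac-1-[2,5-dimethoxy-4-(4,4,5,5-tetramethyl-1,3,2-dioxaborolan-2-yl)phenyl]propan-1-ol F6. Near-neutral oxidation of F6 (NaBO3·4H2O, THF/H2O, rt) should then give 5.

Step 1. Hydride transfer from the β-hydrogens of the ethyl Grignard reagent may reduce the hindered, electron-rich aldehyde instead of adding to it. The fallback sets out from 1 and returns at 2. Vinylmagnesium bromide (THF, -78 °C), which cannot transfer hydride in this way, should give rac-1-(4-bromo-2,5-dimethoxyphenyl)prop-2-en-1-ol F7. Diimide reduction of the terminal alkene (2-nitrobenzenesulfonyl hydrazide, Et3N, CH2Cl2, rt) should then give 2 with the aryl bromide intact.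

**Further compounds**

F1 | step 3 | (2S,3R)-3-(4-hydroxy-2,5-dimethoxyphenyl)-2-methylpentanal | CC[C@@H](c1cc(OC)c(O)cc1OC)[C@H](C)C=O
F2 | step 3 | (2S,3R)-3-(4-hydroxy-2,5-dimethoxyphenyl)-2-methyl-1-(2,4,5-trimethoxyphenyl)pentan-1-ol (carbinol mixture) | CC[C@@H](c1cc(OC)c(O)cc1OC)[C@H](C)C(O)c1cc(OC)c(OC)cc1OC
F3 | step 3 | (Z)-trimethyl{[1-(2,4,5-trimethoxyphenyl)prop-1-enyl]oxy}silane | C/C=C(\O[Si](C)(C)C)c1cc(OC)c(OC)cc1OC
F4 | step 3 | (2R,3S,4S,5R)-5-(4-hydroxy-2,5-dimethoxyphenyl)-2,4-dimethyl-1,3-bis(2,4,5-trimethoxyphenyl)heptan-1-one | CC[C@@H](c1cc(OC)c(O)cc1OC)[C@H](C)[C@H](c1cc(OC)c(OC)cc1OC)[C@@H](C)C(=O)c1cc(OC)c(OC)cc1OC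
F5 | step 3 | (2R,3S,4S,5R)-5-(4-hydroxy-2,5-dimethoxyphenyl)-2,4-dimethyl-1,3-bis(2,4,5-trimethoxyphenyl)heptan-1-ol (carbinol mixture) | CC[C@@H](c1cc(OC)c(O)cc1OC)[C@H](C)[C@H](c1cc(OC)c(OC)cc1OC)[C@@H](C)C(O)c1cc(OC)c(OC)cc1OC
F6 | step 2 | rac-1-[2,5-dimethoxy-4-(4,4,5,5-tetramethyl-1,3,2-dioxaborolan-2-yl)phenyl]propan-1-ol | CCC(O)c1cc(OC)c(B2OC(C)(C)C(C)(C)O2)cc1OC
F7 | step 1 | rac-1-(4-bromo-2,5-dimethoxyphenyl)prop-2-en-1-ol | C=CC(O)c1cc(OC)c(Br)cc1OC
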